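**Retrosynthetic overview**
1. Target acid 14 ⇐ methyl ester 13 (saponification).
2. The 1,2-dioxane (the only ring, closed in step 6) ⇐ acyclic hydroperoxy ketal 11, by forming the C3–O bond in an enantioselective 6-exo peroxy-Michael addition; C6 is then corrected by anomeric equilibration.
3. 11 ⇐ keto enoate 10 (ketone converted to the α-methoxy hydroperoxide).
4. 10 ⇐ ketone 8 + methyl acrylate 9 (cross-metathesis); 8 ⇐ nitrile 5 + but-3-enylmagnesium bromide 6.
5. 5 ⇐ (E)-1-iodoundec-1-ene 3 + hex-5-ynenitrile 4 (Sonogashira); 3 ⇐ undec-1-yne 1.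

The target is 2-[(3S,6R)-6-[(6E)-hexadec-6-en-4-yn-1-yl]-6-methoxy-1,2-dioxan-3-yl]acetic acid. The methoxy group and the CH2CO2H group are cis, so in the chair the methoxy group is axial and both carbon substituents are equatorial.

Assumption: the facial sense of the new cyclisation (step 6) cannot be predicted with certainty; the (S)-catalyst from L-tert-leucine is written, SMILES O=C(Nc1cc(cc(c1)C(F)(F)F)C(F)(F)F)N[C@@H](C(C)(C)C)CN=P(c1ccc(OC)cc1)(c1ccc(OC)cc1)c1ccc(OC)cc1, and its mirror image is used if it gives the 3R series.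

**Step 1**
Reactants: 1 undec-1-yne
Product: 3 (E)-1-iodoundec-1-ene, via alkenylzirconocene chloride 2 (not isolated)
Conditions: Cp2Zr(H)Cl (1.2 equiv), THF, rt; then I2 (1.2 equiv), 0 °C
Reagents that add atoms: iodine, II
Why: Hydrozirconation with the Schwartz reagent is a syn, anti-Markovnikov addition and iododezirconation proceeds with retention, so only the E-vinyl iodide forms.

**Step 2**
Reactants: 3 (E)-1-iodoundec-1-ene; 4 hex-5-ynenitrile
Product: 5 (7E)-heptadec-7-en-5-ynenitrile
Conditions: PdCl2(PPh3)2 (2 mol%), CuI (4 mol%), Et3N (3 equiv), THF, rt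
Reagents that add atoms: none
Why: Sonogashira coupling of a vinyl iodide with a terminal alkyne retains the E geometry and tolerates the nitrile.

**Step 3**
Reactants: 5 (7E)-heptadec-7-en-5-ynenitrile; 6 but-3-enylmagnesium bromide (commercial 0.5 M solution in THF)
Product: 8 (11E)-henicosa-1,11-dien-9-yn-5-one, via bromomagnesium ketimine 7 (not isolated)
Conditions: 6 (1.5 equiv), CuBr·SMe2 (2 mol%), THF, 0 → 45 °C; then 1 M aq HCl, 0 °C → rt
Reagents that add atoms: water, O
Why: CuBr-catalysed Grignard addition to a nitrile stops at the N-magnesio ketimine, which cannot add a second equivalent, and acidic hydrolysis releases the ketone without touching the enyne.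

**Step 4**
Reactants: 8 (11E)-henicosa-1,11-dien-9-yn-5-one; 9 methyl acrylate (5 equiv)
Product: 10 methyl (2E,12E)-6-oxodocosa-2,12-dien-10-ynoate
Conditions: second-generation Hoveyda–Grubbs catalyst RuCl2(H2IMes)(=CH-C6H4-2-OiPr) (3 mol%), CH2Cl2, 40 °C
Reagents that add atoms: none
Why: Olefin cross-metathesis of a terminal alkene with an acrylate is strongly E-selective, and the internal, conjugated enyne is far less reactive toward the ruthenium carbene than the monosubstituted alkene.

**Step 5**
Reactants: 10 methyl (2E,12E)-6-oxodocosa-2,12-dien-10-ynoate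
Product: 11 methyl (2E,12E)-6-hydroperoxy-6-methoxydocosa-2,12-dien-10-ynoate (racemic at C6)
Conditions: urea·H2O2 (4 equiv), Sc(OTf)3 (10 mol%), MeOH, 0 °C → rt (ruthenium residues removed beforehand)
Reagents that add atoms: hydrogen peroxide (from urea–hydrogen peroxide), OO; methanol, CO
Why: Lewis-acid-catalysed hydroperoxyketalisation, in which Sc(OTf)3 turns the ketone into a methoxy oxocarbenium ion that is captured by H2O2, while the enoate and enyne are inert and no base is present to trigger cyclisation.

**Step 6**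
Reactants: 11 methyl (2E,12E)-6-hydroperoxy-6-methoxydocosa-2,12-dien-10-ynoate
Product: 13 methyl 2-[(3S,6R)-6-[(6E)-hexadec-6-en-4-yn-1-yl]-6-methoxy-1,2-dioxan-3-yl]acetate, via C6-epimeric dioxane ester 12 (not isolated)
Conditions: iminophosphorane–urea catalyst (S)-ArNHC(O)NH–CH(tBu)–CH2–N=P(C6H4-4-OMe)3, Ar = 3,5-(CF3)2C6H3 (10 mol%), toluene, −20 °C; then CSA (0.3 equiv), CH2Cl2, rt
Reagents that add atoms: none
Why: Proposed new method: a catalytic enantioselective 6-exo-trig peroxy-Michael cyclisation in which the iminophosphorane deprotonates the hydroperoxide (far more acidic than the alcohols this catalyst class already activates), the aminophosphonium and urea N–H groups hold the peroxide anion and the enoate carbonyl in a chair-like ion-pair transition state so that the C3–O bond forms on one enoate face (3S) for both C6 antipodes of 11, giving 13 and its C6 epimer 12, and the ester enolate is protonated by the aminophosphonium before it can expel alkoxide; CSA then epimerises C6 alone, through reversible ionisation of the ring C6–O bond to the methoxy-stabilised oxocarbenium ion, to the anomerically favoured 13 (axial OMe, both carbon substituents equatorial); the closest known reactions are the bifunctional-iminophosphorane-catalysed enantioselective intramolecular oxa-Michael addition of alcohols to α,β-unsaturated esters and the racemic amine-mediated peroxy-Michael closure of hydroperoxy ketals to 3-methoxy-1,2-dioxanes.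

**Step 7**
Reactants: 13 methyl 2-[(3S,6R)-6-[(6E)-hexadec-6-en-4-yn-1-yl]-6-methoxy-1,2-dioxan-3-yl]acetate
Product: 14 2-[(3S,6R)-6-[(6E)-hexadec-6-en-4-yn-1-yl]-6-methoxy-1,2-dioxan-3-yl]acetic acid (target)
Conditions: LiOH·H2O (3 equiv), THF/H2O (3:1), 0 °C; then 0.5 M aq HCl to pH 4, 0 °C
Reagents that add atoms: lithium hydroxide, [Li+].[OH-]
Why: Saponification of the methyl ester by hydroxide is much faster at 0 °C than enolisation toward retro-Michael opening, and the dialkyl peroxyketal survives cold dilute base and a brief cold acidification, so neither stereocentre is touched.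

**Compound list**
1 | undec-1-yne | CCCCCCCCCC#C | starting material
2 | (E)-undec-1-enylzirconocene chloride | CCCCCCCCC/C=C/[Zr](Cl)(C1C=CC=C1)C1C=CC=C1 | intermediate
3 | (E)-1-iodoundec-1-ene | CCCCCCCCC/C=C/I | intermediate
4 | hex-5-ynenitrile | C#CCCCC#N | starting material
5 | (7E)-heptadec-7-en-5-ynenitrile | CCCCCCCCC/C=C/C#CCCCC#N | intermediate
6 | but-3-enylmagnesium bromide | C=CCC[Mg]Br | starting material
7 | bromomagnesium ketimine of 8 | CCCCCCCCC/C=C/C#CCCCC(=N[Mg]Br)CCC=C | intermediate
8 | (11E)-henicosa-1,11-dien-9-yn-5-one | CCCCCCCCC/C=C/C#CCCCC(=O)CCC=C | intermediate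
9 | methyl acrylate | C=CC(=O)OC | starting material
10 | methyl (2E,12E)-6-oxodocosa-2,12-dien-10-ynoate | CCCCCCCCC/C=C/C#CCCCC(=O)CC/C=C/C(=O)OC | intermediate
11 | methyl (2E,12E)-6-hydroperoxy-6-methoxydocosa-2,12-dien-10-ynoate, racemic at C6 | CCCCCCCCC/C=C/C#CCCCC(OC)(OO)CC/C=C/C(=O)OC | intermediate
12 | methyl 2-[(3S,6S)-6-[(6E)-hexadec-6-en-4-yn-1-yl]-6-methoxy-1,2-dioxan-3-yl]acetate | CCCCCCCCC/C=C/C#CCCC[C@@]1(OC)CC[C@@H](CC(=O)OC)OO1 | intermediate
13 | methyl 2-[(3S,6R)-6-[(6E)-hexadec-6-en-4-yn-1-yl]-6-methoxy-1,2-dioxan-3-yl]acetate | CCCCCCCCC/C=C/C#CCCC[C@]1(OC)CC[C@@H](CC(=O)OC)OO1 | intermediate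
14 | 2-[(3S,6R)-6-[(6E)-hexadec-6-en-4-yn-1-yl]-6-methoxy-1,2-dioxan-3-yl]acetic acid | CCCCCCCCC/C=C/C#CCCC[C@]1(OC)CC[C@@H](CC(=O)O)OO1 | target

**Totals**
Total step count: 7. Longest linear sequence: 7 steps (1 → 3 → 5 → 8 → 10 → 11 → 13 → 14).

**Three steps most likely to fail**

Step 6 (the proposed new cyclisation). The risks are three:
- The C6 antipode of 11 that is mismatched with the catalyst may react slowly or with lower face selectivity. The step then becomes a kinetic resolution, and the recovered hydroperoxide can be racemised under the step 5 conditions and recycled.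
- The peroxide anion may degrade the aminophosphonium catalyst.
- Retro-Michael opening may erode the ee.
- In addition, the acid equilibration is expected to favour 13 by roughly 5:1 or better rather than completely, so residual 12 would be separated and re-equilibrated.

The fallback sets out from 11 and uses known chemistry. Et2NH in CF3CH2OH at rt effects the racemic peroxy-Michael closure. It gives 13 and 12 together with their mirror images, methyl 2-[(3R,6S)-6-[(6E)-hexadec-6-en-4-yn-1-yl]-6-methoxy-1,2-dioxan-3-yl]acetate F1 and methyl 2-[(3R,6R)-6-[(6E)-hexadec-6-en-4-yn-1-yl]-6-methoxy-1,2-dioxan-3-yl]acetate F2. CSA in CH2Cl2 converges 12 to 13 and F2 to F1. Preparative HPLC on a chiral stationary phase (amylose tris(3,5-dimethylphenylcarbamate)) then separates 13 from F1, and the route is rejoined at 13.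

Step 4 (cross-metathesis next to a conjugated enyne). The ruthenium carbene may engage the alkyne (enyne metathesis) or the internal alkene of the enyne. The fallback avoids metathesis; it sets out from nitrile 5 and bypasses 8. Addition of commercial [2-(1,3-dioxan-2-yl)ethyl]magnesium bromide (CuBr·SMe2 cat., THF, 45 °C) gives the bromomagnesium ketimine of the keto acetal F3. Cold 1 M aq HCl hydrolyses it to (9E)-1-(1,3-dioxan-2-yl)nonadec-9-en-7-yn-3-one F4. 2 M HCl in THF at 40 °C unmasks (10E)-4-oxoicos-10-en-8-ynal F5. Wittig olefination with Ph3P=CHCO2Me in CH2Cl2 at rt is chemoselective for the aldehyde and E-selective, and it returns the route at 10.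

Step 5 (one-pot hydroperoxyketalisation). The ketone may give mixtures of the gem-dihydroperoxide, the dimethyl ketal and the desired mixed peroxyketal. The fallback sets out from 10 and separates the two events. HC(OMe)3 and PPTS in MeOH give methyl (2E,12E)-6,6-dimethoxydocosa-2,12-dien-10-ynoate F6. Anhydrous H2O2 in Et2O with catalytic CSA at 0 °C then exchanges one methoxy group (perhydrolysis of a ketal) and returns the route at 11.

**Further compounds**
F1 | step 6 | methyl 2-[(3R,6S)-6-[(6E)-hexadec-6-en-4-yn-1-yl]-6-methoxy-1,2-dioxan-3-yl]acetate | CCCCCCCCC/C=C/C#CCCC[C@@]1(OC)CC[C@H](CC(=O)OC)OO1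
F2 | step 6 | methyl 2-[(3R,6R)-6-[(6E)-hexadec-6-en-4-yn-1-yl]-6-methoxy-1,2-dioxan-3-yl]acetate | CCCCCCCCC/C=C/C#CCCC[C@]1(OC)CC[C@H](CC(=O)OC)OO1
F3 | step 4 | bromomagnesium ketimine of (9E)-1-(1,3-dioxan-2-yl)nonadec-9-en-7-yn-3-one | CCCCCCCCC/C=C/C#CCCCC(=N[Mg]Br)CCC1OCCCO1
F4 | step 4 | (9E)-1-(1,3-dioxan-2-yl)nonadec-9-en-7-yn-3-one | CCCCCCCCC/C=C/C#CCCCC(=O)CCC1OCCCO1
F5 | step 4 | (10E)-4-oxoicos-10-en-8-ynal | CCCCCCCCC/C=C/C#CCCCC(=O)CCC=O
F6 | step 5 | methyl (2E,12E)-6,6-dimethoxydocosa-2,12-dien-10-ynoate | CCCCCCCCC/C=C/C#CCCCC(OC)(OC)CC/C=C/C(=O)OC
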